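E is the substrate, and the ledger here follows its moles, because it is the limiting reagent: 0.078 M stands against 0.0936 M of Q. The set-ups share this charge and differ in vessel and dosing.

| flask | E | Q | remark | time |
|---|---|---|---|---|
| south-east | 0.078 M | 0.0936 M | run made earlier |  |
| east | 0.078 M | 0.13 M | run made earlier |  |
| west | 0.078 M | 0.21 M | run made earlier |  |
| gamma | 0.078 M | 0.0936 M | one stirred flow tank at steady state, fed with the mixture as stated, mean residence time 4.0 h |  |
| zeta | 0.078 M | 0.0936 M (fed, over 4.00 h) | a stirred flask in which Q is dosed at a steady rate over 4.00 h without added volume, worked up at 4.0 h | 4.0 h |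
| epsilon | 0.078 M (fed, over 4.00 h) | 0.0936 M | a stirred flask in which E is dosed at a steady rate over 4.00 h without added volume, worked up at 4.0 h | 4.0 h |
| alpha | 0.078 M | 0.0936 M | a closed flask charged with all of it at once and left for 4.0 h | 4.0 h |

| south-east: time / h | south-east: L / % | east: time / h | east: L / % | west: time / h | west: L / % |
|---|---|---|---|---|---|
| 1.00 | 78.9 | 1.00 | 90.1 | 0.500 | 94.5 |
| 2.00 | 87.5 | 2.00 | 93.8 | 1.33 | 95.3 |
| 3.00 | 87.4 | 3.00 | 93.4 | 2.50 | 96.3 |
| 4.00 | 87.7 | 4.00 | 92.9 | 4.00 | 97.2 |

(scatter of a reading: 1 percentage point)

- the stated concentrations are those of everything mixed, before any reaction; amounts are the same in each set-up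
- the feed brings no volume worth counting
- the earlier runs were made in a closed, stirred flask

- the set-up with the highest amount of L at the outlet or at the end, in percent of the E put in ("none" if the first two lie within 2 percentage points) (gamma / zeta / epsilon / alpha / none)
- amount of L at the outlet or at the end, in percent of the E put in, gamma
- amount of L at the outlet or at the end, in percent of the E put in, zeta
- amount of L at the outlet or at the end, in percent of the E put in, epsilon
- amount of L at the outlet or at the end, in percent of the E put in, alpha

First entry: L. The south-east run has alpha's charge, and its last three readings average 87.5% of the E.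

Second entry: the remaining 12.5%, which the readings do not identify. The west run, with 0.21 M of Q, reads 97.2% as L at its end.

Third entry: E still open at work-up. The first west reading is 94.5% at 0.500 h, with a mean c_Q of 0.173 M. This reading carries the scatter.

k = −ln(share of E left) / (t · c_Q) = 33.5 /M/h

τ = 1 / (k · c_Q) = 0.319 h at the charged c_Q

This τ is the lifetime of E against Q, and in this reckoning it grows as c_Q falls.

Alpha has 12.5 lifetimes in 4.0 h, so its third entry is reckoned closed and its L stands near 87.5%.

In zeta, the dosed Q equals the E charged at 3.33 h. If each E has then taken one Q, the excess reaches 0.0156 M at the end of the dose. That gives a lifetime of 1.91 h, longer than the 0.667 h remaining. Zeta's third entry therefore stays open. Epsilon's last E meets the same excess, so its entry stays open too.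

This ledger puts alpha first and gives no figure for the dosed flasks.

The forecast names alpha, with 76% for gamma, 82% for zeta, 78% for epsilon and 87.6% for alpha, holding that “The lag is smaller for Q dosing”.

    E + Q → L + X (k = 0.760 /M/min)
    E + L → J (k = 0.0230 /M/min)
    E + X → G (k = 0.0370 /M/min)
    E ⇌ D (K = 0.510, k = 0.00320 /min)

Alpha gives 88.5%, gamma 71.6%, epsilon 78.5% and zeta 68.7%, which is 13 percentage points under the forecast. At 2.00 h, zeta held Q at 14.4% of its charge beside E at 34.8%. The τ reckoned from the west reading, 0.319 h at the full charge, becomes 2.22 h at that c_Q. With the constant of the first step in the scheme, the two stand at 0.234 h and 1.63 h. A neighbour of alpha, charged with 0.37 M of Q, has by that same constant a lifetime of 0.0593 h at that charge, and its L ends at 98.4%.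

Readings and results are calculated with constants of no real substance, noise included.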